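**Plan**
- Retrosynthesis: the enol-lactone C–O bond and the ring–acyl C–C bond are cut first (lactonisation and O-to-C acyl shift on an open-chain triketone). The carbocycle is then cut at two bonds, carbonyl C7–quaternary C8 and enol C5–acyl-bearing C6, which leads back to a dienyl diazoketone. That is cut at C4–C4a and the lactone (carbene-catalysed annulation of an acylpyruvate with cinnamaldehyde), at the oxalyl–CH2 bond (Claisen) and at the two prenyl C–C bonds.
- Forward: diprenyl ketone → acylpyruvate → δ-lactone closed on the pyruvate oxygen (C4 set here) → silyl dienol ether and diazoketone → light builds the carbocycle → the lactone is opened, the acyl group is put on, and the lactone is closed again on the enol oxygen next to C8.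
- Enabling feature: the carbocycle of the target (C4a, C5, C6, C7, C8, C8a) is a 6,6-disubstituted cyclohexa-2,4-dienone, the closed valence isomer of a (Z)-dienylketene. The δ-lactone on the other enol oxygen serves as a temporary ring that holds this Z geometry and carries C4.
- Stereochemistry: C4 (S) comes from the catalyst-controlled conjugate addition in step 4; the acyl stereocentre (R) is bought with acid 16; C8 carries two identical groups.

Key step: step 8

Assumption: (R)-2-methylbutanoic acid is bought enantiopure, and the triazolium salt is used as the enantiomer that delivers 4S; 6, 15, 18 and 19 are drawn as one tautomer each.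

Step 1
Reactants: 1 ethyl acetoacetate; 2 prenyl bromide (1-bromo-3-methylbut-2-ene, 2.2 equiv)
Product: 3 ethyl 2-acetyl-5-methyl-2-(3-methylbut-2-en-1-yl)hex-4-enoate
Conditions: NaH (2.2 equiv), THF, 0 to 50 °C
Reagents that add atoms: none
Why: Twofold C-alkylation of the acetoacetate enolate (acetoacetic ester alkylation) with a reactive allylic bromide puts both prenyl groups on the carbon that becomes the quaternary ring carbon.

Step 2
Reactants: 3 ethyl 2-acetyl-5-methyl-2-(3-methylbut-2-en-1-yl)hex-4-enoate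
Product: 4 6-methyl-3-(3-methylbut-2-en-1-yl)hept-5-en-2-one
Conditions: LiCl, H2O, DMSO, 150 °C
Reagents that add atoms: none
Why: Krapcho dealkoxycarbonylation removes the ester from the non-enolisable quaternary carbon without retro-Claisen cleavage and leaves the methyl ketone.

Step 3
Reactants: 4 6-methyl-3-(3-methylbut-2-en-1-yl)hept-5-en-2-one; 5 diallyl oxalate
Product: 6 allyl 8-methyl-5-(3-methylbut-2-en-1-yl)-2,4-dioxonon-7-enoate
Conditions: LiHMDS (1.1 equiv), THF, −78 °C; then 5, −78 to 0 °C; aq. HCl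
Reagents that add atoms: none
Why: Crossed Claisen condensation of the kinetic methyl-side enolate with a non-enolisable oxalate should give the 2,4-dioxo ester, and the released alkoxide deprotonates the product so that the equilibrium is driven forward.

Step 4
Reactants: 6 allyl 8-methyl-5-(3-methylbut-2-en-1-yl)-2,4-dioxonon-7-enoate; 7 (E)-cinnamaldehyde
Product: 8 allyl (4S)-5-[5-methyl-2-(3-methylbut-2-en-1-yl)hex-4-enoyl]-2-oxo-4-phenyl-3,4-dihydro-2H-pyran-6-carboxylate
Conditions: cis-2-mesityl-5a,10b-dihydro-4H,6H-indeno[2,1-b][1,2,4]triazolo[4,3-d][1,4]oxazin-2-ium chloride (10 mol %; the antipode that gives (4S)-8), DBU (20 mol %), 3,3',5,5'-tetra-tert-butyldiphenoquinone (1.1 equiv), PhMe, 20 °C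
Reagents that add atoms: none
Why: Oxidative N-heterocyclic carbene catalysis turns the enal into an α,β-unsaturated acyl azolium, the dicarbonyl carbon adds to its β-carbon (Michael addition) from the face left open by the aminoindanol backbone, which sets C4 as S, and the more enolised, less hindered pyruvate oxygen should close the lactone.

Step 5
Reactants: 8 allyl (4S)-5-[5-methyl-2-(3-methylbut-2-en-1-yl)hex-4-enoyl]-2-oxo-4-phenyl-3,4-dihydro-2H-pyran-6-carboxylate
Product: 9 allyl (4S)-5-{1-[(tert-butyldimethylsilyl)oxy]-5-methyl-2-(3-methylbut-2-en-1-yl)hexa-1,4-dien-1-yl}-2-oxo-4-phenyl-3,4-dihydro-2H-pyran-6-carboxylate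
Conditions: TBSOTf, Et3N, CH2Cl2, 0 to 20 °C
Reagents that add atoms: tert-butyldimethylsilyl trifluoromethanesulfonate, CC(C)(C)[Si](C)(C)OS(=O)(=O)C(F)(F)F
Why: Soft enolisation (O-silylation of the ketone, then loss of its only α-hydrogen, that of the diprenylmethine) should give the cross-conjugated silyl dienol ether, which has no E/Z isomers because both carbon substituents are prenyl, while the weak amine base leaves the hydrogen at C4 alone.

Step 6
Reactants: 9 allyl (4S)-5-{1-[(tert-butyldimethylsilyl)oxy]-5-methyl-2-(3-methylbut-2-en-1-yl)hexa-1,4-dien-1-yl}-2-oxo-4-phenyl-3,4-dihydro-2H-pyran-6-carboxylate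
Product: 10 (4S)-5-{1-[(tert-butyldimethylsilyl)oxy]-5-methyl-2-(3-methylbut-2-en-1-yl)hexa-1,4-dien-1-yl}-2-oxo-4-phenyl-3,4-dihydro-2H-pyran-6-carboxylic acid
Conditions: Pd(PPh3)4 (5 mol %), HCO2H, Et3N, THF, 20 °C
Reagents that add atoms: none
Why: Palladium-catalysed allyl transfer to formate (Tsuji–Trost deallylation) frees the acid under buffered conditions that spare the enol lactone, the silyl dienol ether and the prenyl groups.

Step 7
Reactants: 10 (4S)-5-{1-[(tert-butyldimethylsilyl)oxy]-5-methyl-2-(3-methylbut-2-en-1-yl)hexa-1,4-dien-1-yl}-2-oxo-4-phenyl-3,4-dihydro-2H-pyran-6-carboxylic acid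
Product: 12 (4S)-5-{1-[(tert-butyldimethylsilyl)oxy]-5-methyl-2-(3-methylbut-2-en-1-yl)hexa-1,4-dien-1-yl}-6-(diazoacetyl)-4-phenyl-3,4-dihydro-2H-pyran-2-one, via acid chloride 11 (not isolated)
Conditions: Me2C=C(Cl)NMe2, CH2Cl2, 0 °C; then Me3SiCHN2, CaO, MeCN–THF, 0 °C
Reagents that add atoms: (trimethylsilyl)diazomethane, C[Si](C)(C)C=[N+]=[N-]
Why: Acid chloride formation with a neutral chloroenamine and acylation of the diazoalkane with loss of the silyl group (first half of an Arndt–Eistert sequence) should give the diazoketone without amine base, so that no vinylketene can form and racemise C4.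

Step 8
Reactants: 12 (4S)-5-{1-[(tert-butyldimethylsilyl)oxy]-5-methyl-2-(3-methylbut-2-en-1-yl)hexa-1,4-dien-1-yl}-6-(diazoacetyl)-4-phenyl-3,4-dihydro-2H-pyran-2-one
Product: 14 (4S)-5-[(tert-butyldimethylsilyl)oxy]-6,6-bis(3-methylbut-2-en-1-yl)-4-phenyl-3,4-dihydro-2H-chromene-2,7(6H)-dione, via ketene 13 (not isolated)
Conditions: hν (440 nm LEDs), degassed PhMe (0.01 M), 20 °C
Reagents that add atoms: none
Why: Light expels N2 from the s-Z diazoketone while the alkenyl carbon C6 of the dihydropyranone shifts from the carbonyl carbon to the diazo carbon (photochemical Wolff rearrangement), which makes the first C–C bond (C8–C8a of 14) and gives dienylketene 13; its ketene carbon then bonds to the diprenyl-substituted terminus of the silyl dienol ether in a thermal disrotatory 6π electrocyclisation, which makes the second C–C bond (C6–C7 of 14) and the quaternary carbon. The closest known reaction type is the photochemical Wolff rearrangement of unsaturated diazoketones to vinylketenes, joined to the electrocyclic closure of dienylketenes to cyclohexa-2,4-dienones, which is the thermal reverse of the photochemical ring opening of 6,6-disubstituted cyclohexa-2,4-dienones. One ring is closed, the six-membered carbocycle, by 6π electrocyclisation of a hexatriene whose central double bond is the endocyclic C5=C6 bond of the lactone. No new stereocentre arises, because the new quaternary carbon carries two identical prenyl groups, and C4 has no bond that is broken or made acidic in the step. The step needs the ketene and the dienol ether cis on the central double bond, C–C instead of C–O closure, and rearrangement instead of carbene addition to a prenyl alkene: the δ-lactone ring fixes the cis geometry, both enol oxygens are capped (lactone and silyl ether), and metal-free irradiation favours the concerted shift.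

Step 9
Reactants: 14 (4S)-5-[(tert-butyldimethylsilyl)oxy]-6,6-bis(3-methylbut-2-en-1-yl)-4-phenyl-3,4-dihydro-2H-chromene-2,7(6H)-dione
Product: 15 methyl (3S)-3-[2-hydroxy-5,5-bis(3-methylbut-2-en-1-yl)-4,6-dioxocyclohex-1-en-1-yl]-3-phenylpropanoate
Conditions: MeOH, Et3N, 0 to 20 °C; aq. citric acid
Reagents that add atoms: methanol, CO
Why: Transesterification of the enol lactone, an activated vinylogous anhydride, opens the temporary ring to the methyl ester, and the silyl group, then part of a vinylogous silyl ester, should be lost by methanolysis in the same flask.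

Step 10
Reactants: 15 methyl (3S)-3-[2-hydroxy-5,5-bis(3-methylbut-2-en-1-yl)-4,6-dioxocyclohex-1-en-1-yl]-3-phenylpropanoate; 16 (R)-2-methylbutanoic acid
Product: 18 methyl (3S)-3-{2,6-dihydroxy-5-[(2R)-2-methylbutanoyl]-3,3-bis(3-methylbut-2-en-1-yl)-4-oxocyclohexa-1,5-dien-1-yl}-3-phenylpropanoate, via enol ester 17 (not isolated)
Conditions: DCC, DMAP, CH2Cl2, 0 to 20 °C
Reagents that add atoms: none
Why: Carbodiimide O-acylation followed by the DMAP-mediated O-to-C acyl shift known for enol esters of cyclic 1,3-diones should place the acyl group on the only CH2 carbon between two carbonyl groups, the product being drained off as its stabilised triketone enolate.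

Step 11
Reactants: 18 methyl (3S)-3-{2,6-dihydroxy-5-[(2R)-2-methylbutanoyl]-3,3-bis(3-methylbut-2-en-1-yl)-4-oxocyclohexa-1,5-dien-1-yl}-3-phenylpropanoate
Product: 19 (3S)-3-{2,6-dihydroxy-5-[(2R)-2-methylbutanoyl]-3,3-bis(3-methylbut-2-en-1-yl)-4-oxocyclohexa-1,5-dien-1-yl}-3-phenylpropanoic acid
Conditions: LiOH, THF–H2O, 0 °C; aq. HCl to pH 3
Reagents that add atoms: lithium hydroxide, [Li+].[OH-]
Why: Saponification of the methyl ester takes place while the ring is held as its enolate, which guards against retro-Michael loss of the side chain and against enolisation next to the 2-methylbutanoyl stereocentre.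

Step 12
Reactants: 19 (3S)-3-{2,6-dihydroxy-5-[(2R)-2-methylbutanoyl]-3,3-bis(3-methylbut-2-en-1-yl)-4-oxocyclohexa-1,5-dien-1-yl}-3-phenylpropanoic acid
Product: 21 (4S)-5-hydroxy-6-[(2R)-2-methylbutanoyl]-8,8-bis(3-methylbut-2-en-1-yl)-4-phenyl-3,4-dihydro-2H-chromene-2,7(8H)-dione, via O-acylisourea 20 (not isolated)
Conditions: DCC, CH2Cl2, 0 °C
Reagents that add atoms: none
Why: Carbodiimide enol-lactonisation under kinetic control should close the six-membered lactone through the free, acidic enol oxygen next to the quaternary carbon, because the other enol oxygen is tied up in the hydrogen-bond chelate with the acyl carbonyl.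

**Compound list**
1 | ethyl acetoacetate | CCOC(=O)CC(C)=O | starting material
2 | prenyl bromide (1-bromo-3-methylbut-2-ene) | CC(C)=CCBr | starting material
3 | ethyl 2-acetyl-5-methyl-2-(3-methylbut-2-en-1-yl)hex-4-enoate | CCOC(=O)C(CC=C(C)C)(CC=C(C)C)C(C)=O | intermediate
4 | 6-methyl-3-(3-methylbut-2-en-1-yl)hept-5-en-2-one | CC(=O)C(CC=C(C)C)CC=C(C)C | intermediate
5 | diallyl oxalate | C=CCOC(=O)C(=O)OCC=C | starting material
6 | allyl 8-methyl-5-(3-methylbut-2-en-1-yl)-2,4-dioxonon-7-enoate | C=CCOC(=O)C(=O)CC(=O)C(CC=C(C)C)CC=C(C)C | intermediate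
7 | (E)-cinnamaldehyde | O=C/C=C/c1ccccc1 | starting material
8 | allyl (4S)-5-[5-methyl-2-(3-methylbut-2-en-1-yl)hex-4-enoyl]-2-oxo-4-phenyl-3,4-dihydro-2H-pyran-6-carboxylate | C=CCOC(=O)C1=C(C(=O)C(CC=C(C)C)CC=C(C)C)[C@H](c2ccccc2)CC(=O)O1 | intermediate
9 | allyl (4S)-5-{1-[(tert-butyldimethylsilyl)oxy]-5-methyl-2-(3-methylbut-2-en-1-yl)hexa-1,4-dien-1-yl}-2-oxo-4-phenyl-3,4-dihydro-2H-pyran-6-carboxylate | C=CCOC(=O)C1=C(C(O[Si](C)(C)C(C)(C)C)=C(CC=C(C)C)CC=C(C)C)[C@H](c2ccccc2)CC(=O)O1 | intermediate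
10 | (4S)-5-{1-[(tert-butyldimethylsilyl)oxy]-5-methyl-2-(3-methylbut-2-en-1-yl)hexa-1,4-dien-1-yl}-2-oxo-4-phenyl-3,4-dihydro-2H-pyran-6-carboxylic acid | OC(=O)C1=C(C(O[Si](C)(C)C(C)(C)C)=C(CC=C(C)C)CC=C(C)C)[C@H](c2ccccc2)CC(=O)O1 | intermediate
11 | (4S)-5-{1-[(tert-butyldimethylsilyl)oxy]-5-methyl-2-(3-methylbut-2-en-1-yl)hexa-1,4-dien-1-yl}-2-oxo-4-phenyl-3,4-dihydro-2H-pyran-6-carbonyl chloride | ClC(=O)C1=C(C(O[Si](C)(C)C(C)(C)C)=C(CC=C(C)C)CC=C(C)C)[C@H](c2ccccc2)CC(=O)O1 | intermediate (not isolated)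
12 | (4S)-5-{1-[(tert-butyldimethylsilyl)oxy]-5-methyl-2-(3-methylbut-2-en-1-yl)hexa-1,4-dien-1-yl}-6-(diazoacetyl)-4-phenyl-3,4-dihydro-2H-pyran-2-one | [N-]=[N+]=CC(=O)C1=C(C(O[Si](C)(C)C(C)(C)C)=C(CC=C(C)C)CC=C(C)C)[C@H](c2ccccc2)CC(=O)O1 | intermediate
13 | (4S)-5-{1-[(tert-butyldimethylsilyl)oxy]-5-methyl-2-(3-methylbut-2-en-1-yl)hexa-1,4-dien-1-yl}-6-(2-oxoethenyl)-4-phenyl-3,4-dihydro-2H-pyran-2-one (dienylketene) | O=C=CC1=C(C(O[Si](C)(C)C(C)(C)C)=C(CC=C(C)C)CC=C(C)C)[C@H](c2ccccc2)CC(=O)O1 | intermediate (not isolated)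
14 | (4S)-5-[(tert-butyldimethylsilyl)oxy]-6,6-bis(3-methylbut-2-en-1-yl)-4-phenyl-3,4-dihydro-2H-chromene-2,7(6H)-dione | O=C1C=C2OC(=O)C[C@@H](c3ccccc3)C2=C(O[Si](C)(C)C(C)(C)C)C1(CC=C(C)C)CC=C(C)C | intermediate
15 | methyl (3S)-3-[2-hydroxy-5,5-bis(3-methylbut-2-en-1-yl)-4,6-dioxocyclohex-1-en-1-yl]-3-phenylpropanoate | COC(=O)C[C@@H](c1ccccc1)C1=C(O)CC(=O)C(CC=C(C)C)(CC=C(C)C)C1=O | intermediate
16 | (R)-2-methylbutanoic acid | CC[C@@H](C)C(=O)O | starting material
17 | methyl (3S)-3-[2-{[(2R)-2-methylbutanoyl]oxy}-5,5-bis(3-methylbut-2-en-1-yl)-4,6-dioxocyclohex-1-en-1-yl]-3-phenylpropanoate (enol ester) | COC(=O)C[C@@H](c1ccccc1)C1=C(OC(=O)[C@H](C)CC)CC(=O)C(CC=C(C)C)(CC=C(C)C)C1=O | intermediate (not isolated)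
18 | methyl (3S)-3-{2,6-dihydroxy-5-[(2R)-2-methylbutanoyl]-3,3-bis(3-methylbut-2-en-1-yl)-4-oxocyclohexa-1,5-dien-1-yl}-3-phenylpropanoate | CC[C@@H](C)C(=O)C1=C(O)C([C@@H](CC(=O)OC)c2ccccc2)=C(O)C(CC=C(C)C)(CC=C(C)C)C1=O | intermediate
19 | (3S)-3-{2,6-dihydroxy-5-[(2R)-2-methylbutanoyl]-3,3-bis(3-methylbut-2-en-1-yl)-4-oxocyclohexa-1,5-dien-1-yl}-3-phenylpropanoic acid | CC[C@@H](C)C(=O)C1=C(O)C([C@@H](CC(=O)O)c2ccccc2)=C(O)C(CC=C(C)C)(CC=C(C)C)C1=O | intermediate
20 | N,N'-dicyclohexyl-O-acylisourea of acid 19 | CC[C@@H](C)C(=O)C1=C(O)C([C@@H](CC(=O)OC(=NC2CCCCC2)NC2CCCCC2)c2ccccc2)=C(O)C(CC=C(C)C)(CC=C(C)C)C1=O | intermediate (not isolated)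
21 | (4S)-5-hydroxy-6-[(2R)-2-methylbutanoyl]-8,8-bis(3-methylbut-2-en-1-yl)-4-phenyl-3,4-dihydro-2H-chromene-2,7(8H)-dione | CC[C@@H](C)C(=O)C1=C(O)C2=C(OC(=O)C[C@H]2c2ccccc2)C(CC=C(C)C)(CC=C(C)C)C1=O | target

Total step count: 12. Longest linear sequence: 12 steps (from 1 to 21).

**Steps most likely to fail**

Step 4. What may go wrong: closure of the lactone through the ketone oxygen instead of the pyruvate oxygen, or poor facial selectivity in the conjugate addition. The fallback sets out from 6 and comes back at 8, and replaces acyl azolium catalysis by iminium catalysis. Compounds 6 and 7, with the enantiomer of 2-[diphenyl(trimethylsilyloxy)methyl]pyrrolidine that leads to 4S (20 mol %) and benzoic acid in CH2Cl2, should give the Michael adduct as its cyclic hemiacetal, allyl (4S)-2-hydroxy-5-[5-methyl-2-(3-methylbut-2-en-1-yl)hex-4-enoyl]-4-phenyl-3,4-dihydro-2H-pyran-6-carboxylate F1. Here the ring closure is reversible and can settle on the less hindered pyruvate oxygen. Oxidation of the lactol with 1,1,1-triacetoxy-1,1-dihydro-1,2-benziodoxol-3(1H)-one in CH2Cl2 then gives lactone 8.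

Step 8. What may go wrong: loss of the ketene to dimerisation or to adventitious nucleophiles before it cyclises, or addition of the carbene to a prenyl double bond. The fallback sets out from 3 and comes back at 15, and builds the carbocycle by ionic condensation. The lithium enolate of 3 (LiHMDS, THF, −78 °C) is acylated with N-acetylimidazole to ethyl 2,2-bis(3-methylbut-2-en-1-yl)-3,5-dioxohexanoate F2. Intramolecular Claisen condensation (NaOEt, EtOH, reflux) should give 2,2-bis(3-methylbut-2-en-1-yl)cyclohexane-1,3,5-trione F3. The carbene-catalysed oxidative annulation of step 4, run on the trione and 7 with whichever catalyst enantiomer is required for 4S, should give (4S)-5-hydroxy-6,6-bis(3-methylbut-2-en-1-yl)-4-phenyl-3,4-dihydro-2H-chromene-2,7(6H)-dione F4; either enol oxygen may close this ring, since both lactones open to the same ester. The methanolysis of step 9 then gives 15.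

Step 12. What may go wrong: closure of the lactone through the chelated enol oxygen next to the acyl group, or acyl migration between the two enol oxygens. The fallback sets out from 14 and comes back at 21, and keeps the oxygen that must be acylated masked until the end. Thiophenol and Et3N (CH2Cl2, 0 °C) open the lactone of 14 to S-phenyl (3S)-3-{2-[(tert-butyldimethylsilyl)oxy]-6-hydroxy-3,3-bis(3-methylbut-2-en-1-yl)-4-oxocyclohexa-1,5-dien-1-yl}-3-phenylpropanethioate F5, with the silyl enol ether left in place. C-acylation with 16 under the conditions of step 10 should give S-phenyl (3S)-3-{2-[(tert-butyldimethylsilyl)oxy]-6-hydroxy-5-[(2R)-2-methylbutanoyl]-3,3-bis(3-methylbut-2-en-1-yl)-4-oxocyclohexa-1,5-dien-1-yl}-3-phenylpropanethioate F6. Fluoride (CsF in MeCN, or Bu4NF buffered with AcOH) then frees the enolate oxygen next to the quaternary carbon, which attacks the thioester and closes the lactone to 21 at the oxygen that carried the silyl group.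

Further compounds
F1 | step 4 | allyl (4S)-2-hydroxy-5-[5-methyl-2-(3-methylbut-2-en-1-yl)hex-4-enoyl]-4-phenyl-3,4-dihydro-2H-pyran-6-carboxylate (lactol, both anomers) | C=CCOC(=O)C1=C(C(=O)C(CC=C(C)C)CC=C(C)C)[C@H](c2ccccc2)CC(O)O1
F2 | step 8 | ethyl 2,2-bis(3-methylbut-2-en-1-yl)-3,5-dioxohexanoate | CCOC(=O)C(CC=C(C)C)(CC=C(C)C)C(=O)CC(C)=O
F3 | step 8 | 2,2-bis(3-methylbut-2-en-1-yl)cyclohexane-1,3,5-trione | O=C1CC(=O)CC(=O)C1(CC=C(C)C)CC=C(C)C
F4 | step 8 | (4S)-5-hydroxy-6,6-bis(3-methylbut-2-en-1-yl)-4-phenyl-3,4-dihydro-2H-chromene-2,7(6H)-dione | O=C1C=C2OC(=O)C[C@@H](c3ccccc3)C2=C(O)C1(CC=C(C)C)CC=C(C)C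
F5 | step 12 | S-phenyl (3S)-3-{2-[(tert-butyldimethylsilyl)oxy]-6-hydroxy-3,3-bis(3-methylbut-2-en-1-yl)-4-oxocyclohexa-1,5-dien-1-yl}-3-phenylpropanethioate | O=C1C=C(O)C([C@@H](CC(=O)Sc2ccccc2)c2ccccc2)=C(O[Si](C)(C)C(C)(C)C)C1(CC=C(C)C)CC=C(C)C
F6 | step 12 | S-phenyl (3S)-3-{2-[(tert-butyldimethylsilyl)oxy]-6-hydroxy-5-[(2R)-2-methylbutanoyl]-3,3-bis(3-methylbut-2-en-1-yl)-4-oxocyclohexa-1,5-dien-1-yl}-3-phenylpropanethioate | CC[C@@H](C)C(=O)C1=C(O)C([C@@H](CC(=O)Sc2ccccc2)c2ccccc2)=C(O[Si](C)(C)C(C)(C)C)C(CC=C(C)C)(CC=C(C)C)C1=O
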